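**Assumption:** germacrane numbering is used throughout (C6 = O‑bearing ring‑fusion carbon, C7 = the other ring‑fusion carbon, C9 = acetoxy carbon, C14 = methyl on C10, C15 = acyloxymethyl carbon on C4). Read this way the target is 6R,7R,9S with a cis‑fused lactone, and C2/C9 are cis across C1=C10 while C6/C15 are cis across C4=C5. All reagents named, including (−)‑B‑allyldiisopinocampheylborane solution, are bought.

## Retrosynthetic overview

1. Target 19 ⇒ open‑chain bromo ester aldehyde 16 by cutting C6–C7. The ten‑membered carbocycle closes first, in a chromium‑mediated intramolecular 2‑(methoxycarbonyl)allylation in which the allyl bromide serves as a β‑acyl carbanion (homoenolate) equivalent; the cis γ‑lactone closes second, in the same flask.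
2. 16 ⇒ terminal alkene 14 + methyl 2‑(bromomethyl)acrylate 15 (cross‑metathesis).
3. 14 ⇒ Z‑vinyl iodide 7 + diene acetal 11 (C1–C2 bond by B‑alkyl Suzuki coupling).
4. 7 and 11 ⇒ propargylic alcohols 4 and 8; CuI‑catalysed anti‑carbomagnesiation fixes both trisubstituted alkene geometries.
5. C9 comes from a Brown allylboration of 3‑(trimethylsilyl)propynal 1; C6 and C7 are set in the ring closure under control of C9.

## Route

**Step 1**
Reactants: 1 3‑(trimethylsilyl)prop‑2‑ynal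
Product: 4 (3S)‑hex‑5‑en‑1‑yn‑3‑ol, via borinate ester 2 (not isolated), via silyl enynol 3 (not isolated)
Conditions: (−)‑Ipc2B(allyl) (1.1 equiv), Et2O, −78 °C; then NaOH, H2O2, MeOH/H2O, 0 °C → rt
Reagents that add atoms: (−)‑B‑allyldiisopinocampheylborane (reagent from (+)‑α‑pinene), C=CCB([C@@H]1C[C@@H]2C[C@H]([C@H]1C)C2(C)C)[C@@H]1C[C@@H]2C[C@H]([C@H]1C)C2(C)C (allyl group; boron and the isopinocampheyl groups stay only in 2)
Why: Brown asymmetric allylboration through a closed chair transition state, in which this reagent attacks the Si face of the ynal and sets C9 as S, after which the basic peroxide/methanol work‑up cleaves both the borinate and the alkynyl C–Si bond.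

**Step 2**
Reactants: 4 (3S)‑hex‑5‑en‑1‑yn‑3‑ol
Product: 7 (3S,1Z)‑1‑iodo‑2‑methylhexa‑1,5‑dien‑3‑yl acetate, via magnesium chelate 5 (not isolated), via iodo alkoxide 6 (not isolated)
Conditions: MeMgBr (3 equiv), CuI (15 mol %), THF, −10 °C → rt; then I2, −78 → 0 °C; then Ac2O, 0 °C → rt
Reagents that add atoms: methylmagnesium bromide, C[Mg]Br; iodine, II; acetic anhydride, CC(=O)OC(C)=O
Why: CuI‑catalysed anti‑carbomagnesiation of the propargylic alkoxide (Duboudin–Jousseaume reaction) puts methyl on the proximal alkyne carbon and magnesium on the terminal carbon cis to the carbinol in a five‑membered chelate, so iodinolysis with retention gives only the Z iodide (C1=C10 geometry) and the remaining magnesium alkoxide is acetylated in the same flask without touching C9.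

**Step 3**
Reactants: 8 prop‑2‑yn‑1‑ol
Product: 11 (2Z)‑4,4‑diethoxy‑2‑ethenylbut‑2‑en‑1‑yl 3‑methylbutanoate, via dienyl magnesium chelate 9 (not isolated), via acetal alkoxide 10 (not isolated)
Conditions: CH2=CHMgBr (3 equiv), CuI (10 mol %), THF, 0 °C → rt; then PhOCH(OEt)2, 0 °C → rt; then (iPrCH2CO)2O, 0 °C → rt
Reagents that add atoms: vinylmagnesium bromide, C=C[Mg]Br; diethyl phenyl orthoformate, CCOC(OCC)Oc1ccccc1; 3‑methylbutanoic anhydride, CC(C)CC(=O)OC(=O)CC(C)C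
Why: The same anti‑carbomagnesiation places the vinyl group on C4 and magnesium on C5 cis to the CH2O group, the alkenyl–magnesium bond is formylated with retention as its diethyl acetal (Bodroux–Chichibabin‑type orthoformate reaction, fixing the C4=C5 geometry), and the single remaining alkoxide is acylated by the anhydride.

**Step 4**
Reactants: 11 (2Z)‑4,4‑diethoxy‑2‑ethenylbut‑2‑en‑1‑yl 3‑methylbutanoate; 7 (3S,1Z)‑1‑iodo‑2‑methylhexa‑1,5‑dien‑3‑yl acetate
Product: 14 (2Z,6Z,8S)‑8‑acetoxy‑7‑methyl‑3‑[(3‑methylbutanoyloxy)methyl]undeca‑2,6,10‑trienal, via alkylborane 12 (not isolated), via coupled acetal 13 (not isolated)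
Conditions: 11 (1.3 equiv), 9‑BBN (1.25 equiv), THF, 0 °C → rt; then 7 (1.0 equiv), PdCl2(dppf) (5 mol %), AsPh3 (10 mol %), Cs2CO3, DMF/H2O, rt; then 1 M HCl, THF, 0 °C
Reagents that add atoms: 9‑borabicyclo[3.3.1]nonane, B1C2CCCC1CCC2 (boron stays only in 12); water, O (aldehyde oxygen of 14)
Why: 9‑BBN hydroborates only the terminal vinyl carbon of the diene (all B–H is consumed before 7 is added), the B‑alkyl Suzuki–Miyaura coupling joins C2 to C1 with retention of the Z iodide geometry, and the acidic work‑up hydrolyses the enal acetal; no stereocentre is formed and C9 is untouched.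

**Step 5**
Reactants: 14 (2Z,6Z,8S)‑8‑acetoxy‑7‑methyl‑3‑[(3‑methylbutanoyloxy)methyl]undeca‑2,6,10‑trienal; 15 methyl 2‑(bromomethyl)prop‑2‑enoate
Product: 16 methyl (2Z,5S,6Z,10Z)‑5‑acetoxy‑2‑(bromomethyl)‑6‑methyl‑10‑[(3‑methylbutanoyloxy)methyl]‑12‑oxododeca‑2,6,10‑trienoate
Conditions: 15 (5 equiv), second‑generation Hoveyda–Grubbs catalyst RuCl2(H2IMes)(=CH–C6H4‑2‑OiPr) (10 mol %), CH2Cl2, 40 °C
Reagents that add atoms: none
Why: Olefin cross‑metathesis in which only the monosubstituted alkene of 14 is reactive, the acrylate partner does not homodimerise, and, as with methacrylates, the trisubstituted enoate forms with the ester trans to the chain (C8 cis to CH2Br), which is the geometry needed for the syn‑selective allylation.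

**Step 6**
Reactants: 16 methyl (2Z,5S,6Z,10Z)‑5‑acetoxy‑2‑(bromomethyl)‑6‑methyl‑10‑[(3‑methylbutanoyloxy)methyl]‑12‑oxododeca‑2,6,10‑trienoate
Product: 19 [(3aR,5S,6Z,10Z,11aR)‑5‑acetoxy‑6‑methyl‑3‑methylidene‑2‑oxo‑2,3,3a,4,5,8,9,11a‑octahydrocyclodeca[b]furan‑10‑yl]methyl 3‑methylbutanoate (CNP0398030.1), via allylchromium 17 (not isolated), via chromium alkoxide 18 (not isolated)
Conditions: CrCl2 (6 equiv), THF, 0.002 M, slow addition of 16, 25 °C; then aq. NH4Cl
Reagents that add atoms: CrCl2, Cl[Cr]Cl (chromium and chlorine stay only in 17 and 18)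
Why: Intramolecular Nozaki–Hiyama‑type (Barbier) 2‑(alkoxycarbonyl)allylation, in which divalent chromium turns the allylic bromide into an allylchromium that acts as a β‑acyl carbanion (homoenolate) equivalent, so the normally electrophilic acrylate β‑carbon C7 attacks the aldehyde carbon C6 through a chair transition state with C8 axial on the (Z)‑allylchromium (syn adduct, hence the cis lactone once the chromium alkoxide closes onto the methyl ester), while the 9S centre chooses the face because allylic 1,3‑strain holds H9 in the plane of the Z C1=C10 alkene with the acetoxy group outside the ring, which places C7 anti to OAc and C11 anti to C9 and so gives 7R and, through the syn chair, 6R.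

## Compound list

1 | 3‑(trimethylsilyl)prop‑2‑ynal | C[Si](C)(C)C#CC=O | starting material
2 | (3S)‑1‑(trimethylsilyl)hex‑5‑en‑1‑yn‑3‑yl diisopinocampheylborinate | C=CC[C@@H](C#C[Si](C)(C)C)OB([C@@H]1C[C@@H]2C[C@H]([C@H]1C)C2(C)C)[C@@H]1C[C@@H]2C[C@H]([C@H]1C)C2(C)C | intermediate
3 | (3S)‑1‑(trimethylsilyl)hex‑5‑en‑1‑yn‑3‑ol | C[Si](C)(C)C#C[C@@H](O)CC=C | intermediate
4 | (3S)‑hex‑5‑en‑1‑yn‑3‑ol | C#C[C@@H](O)CC=C | intermediate
5 | (5S)‑4‑methyl‑5‑(prop‑2‑en‑1‑yl)‑2,5‑dihydro‑1,2‑oxamagnesole (cyclic alkenylmagnesium alkoxide) | C=CC[C@@H]1O[Mg]C=C1C | intermediate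
6 | iodomagnesium (3S,1Z)‑1‑iodo‑2‑methylhexa‑1,5‑dien‑3‑olate | I/C=C(/C)[C@@H](O[Mg]I)CC=C | intermediate
7 | (3S,1Z)‑1‑iodo‑2‑methylhexa‑1,5‑dien‑3‑yl acetate | I/C=C(/C)[C@@H](OC(C)=O)CC=C | intermediate
8 | prop‑2‑yn‑1‑ol | C#CCO | starting material
9 | 4‑ethenyl‑2,5‑dihydro‑1,2‑oxamagnesole | C=CC1=C[Mg]OC1 | intermediate
10 | phenoxymagnesium (2Z)‑4,4‑diethoxy‑2‑ethenylbut‑2‑en‑1‑olate | CCOC(OCC)/C=C(\CO[Mg]Oc1ccccc1)C=C | intermediate
11 | (2Z)‑4,4‑diethoxy‑2‑ethenylbut‑2‑en‑1‑yl 3‑methylbutanoate | CCOC(OCC)/C=C(\COC(=O)CC(C)C)C=C | intermediate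
12 | 9‑[(3Z)‑5,5‑diethoxy‑3‑{[(3‑methylbutanoyl)oxy]methyl}pent‑3‑en‑1‑yl]‑9‑borabicyclo[3.3.1]nonane | CCOC(OCC)/C=C(\COC(=O)CC(C)C)CCB1C2CCCC1CCC2 | intermediate
13 | diethyl acetal of 14 | CCOC(OCC)/C=C(\COC(=O)CC(C)C)CC/C=C(/C)[C@@H](OC(C)=O)CC=C | intermediate
14 | (2Z,6Z,8S)‑8‑acetoxy‑7‑methyl‑3‑[(3‑methylbutanoyloxy)methyl]undeca‑2,6,10‑trienal | O=C/C=C(\COC(=O)CC(C)C)CC/C=C(/C)[C@@H](OC(C)=O)CC=C | intermediate
15 | methyl 2‑(bromomethyl)prop‑2‑enoate | C=C(CBr)C(=O)OC | starting material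
16 | methyl (2Z,5S,6Z,10Z)‑5‑acetoxy‑2‑(bromomethyl)‑6‑methyl‑10‑[(3‑methylbutanoyloxy)methyl]‑12‑oxododeca‑2,6,10‑trienoate | O=C/C=C(\COC(=O)CC(C)C)CC/C=C(/C)[C@@H](OC(C)=O)C/C=C(\CBr)C(=O)OC | intermediate
17 | allylchromium dichloride from 16 (C–Br replaced by C–CrCl2) | O=C/C=C(\COC(=O)CC(C)C)CC/C=C(/C)[C@@H](OC(C)=O)C/C=C(\C[Cr](Cl)Cl)C(=O)OC | intermediate
18 | dichlorochromium alkoxide of the ring‑closed hydroxy ester (6R,7R,9S) | Cl[Cr](Cl)O[C@@H]1/C=C(\COC(=O)CC(C)C)CC/C=C(/C)[C@@H](OC(C)=O)C[C@@H]1C(=C)C(=O)OC | intermediate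
19 | [(3aR,5S,6Z,10Z,11aR)‑5‑acetoxy‑6‑methyl‑3‑methylidene‑2‑oxo‑2,3,3a,4,5,8,9,11a‑octahydrocyclodeca[b]furan‑10‑yl]methyl 3‑methylbutanoate | C=C1C(=O)O[C@@H]2/C=C(\COC(=O)CC(C)C)CC/C=C(/C)[C@@H](OC(C)=O)C[C@H]12 | target

## Step count and risks

Total step count: 6. Longest linear sequence: 5 steps (1 → 4 → 7 → 14 → 16 → 19); step 3 is a one‑step side branch.

**Step 6 (most likely to fail).** A ten‑membered ring is closed at high dilution, and the face selectivity at C6/C7 rests on a conformational model. The syn (cis‑lactone) outcome is typical of (Z)‑2‑(bromomethyl)enoates; the sense relative to C9 is a prediction. Fallback: make the C6–C7 bond between two fragments under reagent control and close the ring at C1–C2 instead. It sets out from 11 and 7. Acid hydrolysis of 11 (1 M HCl, THF) gives the dienal (2Z)‑2‑ethenyl‑4‑oxobut‑2‑en‑1‑yl 3‑methylbutanoate F1. Cross‑metathesis of 7 with 15 under the step‑5 conditions gives methyl (2Z,5S,6Z)‑5‑acetoxy‑2‑(bromomethyl)‑7‑iodo‑6‑methylhepta‑2,6‑dienoate F2. F1 and F2 are joined by the same chromium allylation, now intermolecular and run with CrCl2 and a chiral oxazoline–sulfonamide ligand, to give the cis α‑methylene lactone F3. 9‑BBN then hydroborates the terminal vinyl group to the alkylborane F4, and PdCl2(dppf)/Cs2CO3 at high dilution closes the ring by an intramolecular B‑alkyl Suzuki coupling. This comes back to the route at 19.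

**Step 5.** Cross‑metathesis onto a 1,1‑disubstituted acrylate carrying an allylic bromide has little direct precedent; it is argued by analogy with methacrylates. Fallback: build the bromomethyl enoate by a Morita–Baylis–Hillman sequence, setting out from 7. OsO4 (cat.)/NaIO4/2,6‑lutidine cleaves only the terminal alkene of 7 (the iodoalkene is deactivated) to (3S,4Z)‑5‑iodo‑4‑methyl‑1‑oxopent‑4‑en‑3‑yl acetate F5. Methyl acrylate with DABCO gives methyl (5S,6Z)‑5‑acetoxy‑3‑hydroxy‑7‑iodo‑6‑methyl‑2‑methylidenehept‑6‑enoate F6, as both carbinol epimers, which converge later. F6 is coupled with the borane 12 as in step 4 to the coupled diethyl acetal F7, and the acid work‑up gives the hydroxy enal F8. NBS/Me2S then converts the allylic alcohol into the rearranged primary bromide, which comes back to the route at 16.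

**Step 4.** Three operations are run in one flask, and the hydroboration of a 2‑substituted 1,3‑diene must stop cleanly at the terminal carbon. Fallback: make the C1–C2 bond during the carbomagnesiation and the C3–C4 bond by a second carbomagnesiation, setting out from 4.
- 4 is treated with MeMgBr/CuI as in step 2, and the chelate 5 is trapped with ethylene oxide to give (3Z,5S)‑4‑methylocta‑3,7‑diene‑1,5‑diol F9.
- CBr4/PPh3 at −20 °C brominates only the primary alcohol to (4S,5Z)‑8‑bromo‑5‑methylocta‑1,5‑dien‑4‑ol F10, and TBSOTf/2,6‑lutidine gives the silyl ether F11.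
- Magnesium in THF gives the Grignard reagent F12, which adds to the bromomagnesium alkoxide of 8 (CuI) to form the alkenylmagnesium chelate F13.
- DMF, then 3‑methylbutanoic anhydride and an acidic work‑up, give the silyloxy enal F14.
- HF·pyridine frees the hydroxy enal F15, and Ac2O/DMAP acetylates it, which comes back to the route at 14.

## Further compounds

F1 | step 6 | (2Z)‑2‑ethenyl‑4‑oxobut‑2‑en‑1‑yl 3‑methylbutanoate | O=C/C=C(\COC(=O)CC(C)C)C=C
F2 | step 6 | methyl (2Z,5S,6Z)‑5‑acetoxy‑2‑(bromomethyl)‑7‑iodo‑6‑methylhepta‑2,6‑dienoate | I/C=C(/C)[C@@H](OC(C)=O)C/C=C(\CBr)C(=O)OC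
F3 | step 6 | [(2Z)‑3‑{(2R,3R)‑3‑[(2S,3Z)‑2‑acetoxy‑4‑iodo‑3‑methylbut‑3‑en‑1‑yl]‑4‑methylidene‑5‑oxooxolan‑2‑yl}‑2‑ethenylprop‑2‑en‑1‑yl] 3‑methylbutanoate | C=C1C(=O)O[C@H](/C=C(\COC(=O)CC(C)C)C=C)[C@@H]1C[C@H](OC(C)=O)/C(C)=C\I
F4 | step 6 | 9‑BBN adduct of F3 at the terminal vinyl carbon | C=C1C(=O)O[C@H](/C=C(\COC(=O)CC(C)C)CCB2C3CCCC2CCC3)[C@@H]1C[C@H](OC(C)=O)/C(C)=C\I
F5 | step 5 | (3S,4Z)‑5‑iodo‑4‑methyl‑1‑oxopent‑4‑en‑3‑yl acetate | I/C=C(/C)[C@@H](OC(C)=O)CC=O
F6 | step 5 | methyl (5S,6Z)‑5‑acetoxy‑3‑hydroxy‑7‑iodo‑6‑methyl‑2‑methylidenehept‑6‑enoate (both C3 epimers) | I/C=C(/C)[C@@H](OC(C)=O)CC(O)C(=C)C(=O)OC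
F7 | step 5 | diethyl acetal of F8 | CCOC(OCC)/C=C(\COC(=O)CC(C)C)CC/C=C(/C)[C@@H](OC(C)=O)CC(O)C(=C)C(=O)OC
F8 | step 5 | methyl (5S,6Z,10Z)‑5‑acetoxy‑3‑hydroxy‑6‑methyl‑10‑[(3‑methylbutanoyloxy)methyl]‑2‑methylidene‑12‑oxododeca‑6,10‑dienoate | O=C/C=C(\COC(=O)CC(C)C)CC/C=C(/C)[C@@H](OC(C)=O)CC(O)C(=C)C(=O)OC
F9 | step 4 | (3Z,5S)‑4‑methylocta‑3,7‑diene‑1,5‑diol | OCC/C=C(/C)[C@@H](O)CC=C
F10 | step 4 | (4S,5Z)‑8‑bromo‑5‑methylocta‑1,5‑dien‑4‑ol | BrCC/C=C(/C)[C@@H](O)CC=C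
F11 | step 4 | tert‑butyldimethylsilyl ether of F10 | BrCC/C=C(/C)[C@@H](O[Si](C)(C)C(C)(C)C)CC=C
F12 | step 4 | Grignard reagent from F11 | Br[Mg]CC/C=C(/C)[C@@H](O[Si](C)(C)C(C)(C)C)CC=C
F13 | step 4 | 4‑alkyl‑2,5‑dihydro‑1,2‑oxamagnesole from F12 and 8 | [Mg]1OCC(=C1)CC/C=C(/C)[C@@H](O[Si](C)(C)C(C)(C)C)CC=C
F14 | step 4 | (2Z,6Z,8S)‑8‑(tert‑butyldimethylsilyloxy)‑7‑methyl‑3‑[(3‑methylbutanoyloxy)methyl]undeca‑2,6,10‑trienal | O=C/C=C(\COC(=O)CC(C)C)CC/C=C(/C)[C@@H](O[Si](C)(C)C(C)(C)C)CC=C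
F15 | step 4 | (2Z,6Z,8S)‑8‑hydroxy‑7‑methyl‑3‑[(3‑methylbutanoyloxy)methyl]undeca‑2,6,10‑trienal | O=C/C=C(\COC(=O)CC(C)C)CC/C=C(/C)[C@@H](O)CC=C
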